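Ring B of the target carries its oxygen at C6 and its side chain at C9, the two carbons that flank the C5–C10 fusion bond, and has methyls at C8 and C10. This pattern maps onto 2,6-dimethyl-1,4-benzoquinone. Ring A is therefore disconnected at C1–C10 and C4–C5. A catalytic enantioselective Diels–Alder reaction of 4-methylpenta-1,3-diene with this quinone closes ring A, brings in the gem-dimethyl C4 and sets the quaternary C10 in one operation; C5 forms cis and is corrected later. C6=O and C9=O remain as distinguishable handles. Both partners are commercial and are used directly; the side chain enters later at C9 as an organocerium reagent.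

Key step: step 1

Remarks
- Labdane numbering is used for all ring compounds: ring A = C1–C5/C10, ring B = C5–C10, C17 on C8, C20 on C10, side chain C11–C16.
- The quinone must be the 2,6-dimethyl isomer. The 2,5-isomer would place the ring-B methyl on C7, not C8.
- Assumption: on the usual α-C–H···O binding model the (R)-diphenylprolinol-derived oxazaborolidinium leaves the Si face of the methyl-bearing quinone carbon open, which gives (10S). The sense is to be confirmed in a pilot run; if it is opposite, the (S)-catalyst is used with no other change.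
- C9 of 16 and 17 is drawn as the epimer expected from attack anti to C20; its configuration is irrelevant because C9 becomes sp2 in step 10.

Step 1
Reactants: 1 2,6-dimethyl-1,4-benzoquinone; 2 4-methylpenta-1,3-diene
Product: 3 (4aR,8aS)-2,5,5,8a-tetramethyl-4a,5,8,8a-tetrahydronaphthalene-1,4-dione (cis adduct: 6,9-dioxo, Δ2, Δ7, 5β-H, 10β-CH3)
Conditions: (R)-o-tolyl-oxazaborolidine·HNTf2 (20 mol %), 2 (4 equiv, distilled from maleic anhydride to remove 2-methylpenta-1,3-diene), CH2Cl2, −78 → −40 °C
Reagents that add atoms: none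
Why: The oxazaborolidinium binds the unhindered C6 carbonyl of 1 through the lone pair syn to the C5–H and lowers the LUMO of the adjacent C5=C10 bond, which undergoes a concerted, asynchronous, suprafacial [4+2] addition with the s-cis diene; the closest known reaction type is the oxazaborolidinium-catalysed Diels–Alder reaction of alkylbenzoquinones with 1,3-dienes. Ring A is closed by this intermolecular [4+2] cycloaddition, with C1–C10 and C4–C5 formed in the same event. C10 is set by the catalyst, whose aryl group covers one face of the bound C=C so that the diene reaches C10 on its Si face; C5 follows from suprafacial addition and is therefore cis to the C10 methyl, to be corrected in step 9. Regiochemistry is required and is secured twice: activation at C6=O makes C10 the electrophilic β-carbon, which pairs with the unsubstituted, most nucleophilic diene terminus, and the other orientation would join the gem-dimethyl carbon to a quaternary centre. No site selectivity is needed because the two C=C bonds of 1 are symmetry-equivalent, and endo/exo is irrelevant because the diene carries no stereogenic substituent.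

Step 2
Reactants: 3 cis adduct
Product: 4 (8aS)-2,5,5,8a-tetramethyl-4-(triethylsilyloxy)-8,8a-dihydronaphthalen-1(5H)-one (C5=C6 triethylsilyl dienol ether; C9=O, Δ2, Δ7)
Conditions: TESOTf, Et3N, CH2Cl2, −78 → 0 °C
Reagents that add atoms: triethylsilyl trifluoromethanesulfonate, CC[Si](CC)(CC)OS(=O)(=O)C(F)(F)F
Why: Soft enolisation (silyl enol ether formation) silylates the more basic, less hindered C6 carbonyl and removes its only α-hydrogen (C5–H; C9=O has none), which masks C6 and leaves C9=O as the sole carbonyl.

Step 3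
Reactants: 4 triethylsilyl dienol ether
Product: 5 (8aS)-2,5,5,8a-tetramethyl-4-(triethylsilyloxy)-6,7,8,8a-tetrahydronaphthalen-1(5H)-one (ring A saturated)
Conditions: H2 (3 atm), RhCl(PPh3)3 (5 mol %), benzene, rt
Reagents that add atoms: none
Why: Homogeneous hydrogenation with Wilkinson's catalyst should reduce the cis-disubstituted C2=C3 bond and leave the tri- and tetrasubstituted, conjugated C7=C8 and C5=C6 bonds untouched; it is done here because no side-chain alkene is present yet.

Step 4
Reactants: 6 but-3-yn-1-ol
Product: 7 (but-3-yn-1-yloxy)(tert-butyl)dimethylsilane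
Conditions: TBSCl, imidazole, CH2Cl2, 0 °C → rt
Reagents that add atoms: tert-butyldimethylsilyl chloride, CC(C)(C)[Si](C)(C)Cl
Why: Standard silylation of a primary alcohol, which differentiates this oxygen (future C11) from the one introduced in step 5.

Step 5
Reactants: 7 TBS ether of but-3-yn-1-ol
Product: 10 (E)-5-(tert-butyldimethylsilyloxy)-3-methylpent-2-en-1-ol, via alkenylalane 8 (not isolated), via lithium alkenylalanate 9 (not isolated)
Conditions: Me3Al, Cp2ZrCl2 (25 mol %), CH2Cl2, 0 °C → rt; evaporate; n-BuLi, THF/hexane, −78 → 0 °C; (CH2O)n, rt; aq. Rochelle salt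
Reagents that add atoms: trimethylaluminium, C[Al](C)C; formaldehyde (as paraformaldehyde), C=O
Why: Zirconium-catalysed carboalumination (Negishi) adds CH3–Al syn across the alkyne with Al at the terminus, and the derived alanate is hydroxymethylated with retention, which fixes the E geometry (CH3 cis to CH2OH).

Step 6
Reactants: 10 allylic alcohol
Product: 11 (E)-5-(tert-butyldimethylsilyloxy)-1-(tert-butyldiphenylsilyloxy)-3-methylpent-2-ene
Conditions: TBDPSCl, imidazole, DMF, rt
Reagents that add atoms: tert-butyldiphenylsilyl chloride, CC(C)(C)[Si](Cl)(c1ccccc1)c1ccccc1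
Why: Silylation of the primary allylic alcohol with a group that survives organolithium, methoxide, zinc/acetic acid and acetylation and is removable at the end without touching acetates.

Step 7
Reactants: 11 bis-silyl ether
Product: 12 (E)-5-(tert-butyldiphenylsilyloxy)-3-methylpent-3-en-1-ol
Conditions: CSA (10 mol %), MeOH/CH2Cl2, 0 °C
Reagents that add atoms: none
Why: Acid-catalysed methanolysis cleaves the primary TBS ether much faster than the bulkier TBDPS ether (selective desilylation).

Step 8
Reactants: 12 homoallylic alcohol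
Product: 13 (E)-tert-butyl[(5-iodo-3-methylpent-2-en-1-yl)oxy]diphenylsilane
Conditions: PPh3, I2, imidazole, CH2Cl2, 0 °C
Reagents that add atoms: iodine, II
Why: Appel-type iodination converts the primary alcohol into the iodide by SN2 displacement of the oxyphosphonium ion without touching the alkene.

Step 9
Reactants: 13 side-chain iodide; 5 dienone silyl enol ether
Product: 17 9β-hydroxy-15-(tert-butyldiphenylsilyloxy)labda-7,13E-dien-6-one (5α-H, 10β-CH3), via alkyllithium 14 (not isolated), via organocerium reagent 15 (not isolated), via C9 carbinol silyl dienol ether 16 (not isolated)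
Conditions: 13, t-BuLi (2.1 equiv), Et2O, −78 °C; CeCl3 (anhydrous), THF, −78 °C; 5, −78 → −40 °C; then NaOMe, MeOH, −40 °C → rt (no acidic work-up)
Reagents that add atoms: none
Why: Iodine–lithium exchange and transmetalation give a weakly basic organocerium that adds 1,2 to the hindered, non-enolisable C9 carbonyl (organocerium addition), after which methoxide cleaves the silyl enol ether and equilibrates C5, whose protonation from the α face, anti to the axial C4β and C10 methyls, should give the more stable trans fusion.

Step 10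
Reactants: 17 γ-hydroxy enone
Product: 18 15-(tert-butyldiphenylsilyloxy)labda-8,13E-dien-6-one (5α-H, 10β-CH3)
Conditions: Zn dust (activated), AcOH, 60 °C
Reagents that add atoms: none
Why: Zinc/acetic acid reductive cleavage of a γ-oxygenated enone: two-electron reduction expels the C9 hydroxyl to give the dienol, which should ketonise by kinetic protonation at C7 to the β,γ-unsaturated ketone with the tetrasubstituted C8=C9 bond.

Step 11
Reactants: 18 β,γ-unsaturated ketone
Product: 20 7α-hydroxy-15-(tert-butyldiphenylsilyloxy)labda-8,13E-dien-6-one, via potassium dienolate 19 (not isolated)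
Conditions: KHMDS, THF, −78 °C; 2-(phenylsulfonyl)-3-phenyloxaziridine, −78 °C; AcOH quench at −78 °C
Reagents that add atoms: 2-(phenylsulfonyl)-3-phenyloxaziridine, O=S(=O)(c1ccccc1)N1OC1c1ccccc1
Why: Kinetic deprotonation at the doubly activated C7 gives the extended dienolate, which should take electrophilic oxygen at its α-carbon (Davis enolate hydroxylation) from the α face, axially and away from the β-face methyls, setting 7α-OH without epoxidising either alkene.

Step 12
Reactants: 20 α-hydroxy ketone
Product: 21 15-(tert-butyldiphenylsilyloxy)labda-8,13E-diene-6β,7α-diol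
Conditions: NaBH4, CeCl3·7H2O, MeOH, −40 → 0 °C
Reagents that add atoms: none
Why: Luche-type borohydride reduction in which hydride should reach C6 from the α face, because the β face is blocked by the syn-axial C4β and C10 methyls, giving the axial 6β-alcohol trans to the 7α-hydroxyl.

Step 13
Reactants: 21 diol
Product: 22 6β,7α-diacetoxy-15-(tert-butyldiphenylsilyloxy)labda-8,13E-diene
Conditions: Ac2O, DMAP, pyridine, 50 °C
Reagents that add atoms: acetic anhydride, CC(=O)OC(C)=O
Why: DMAP-catalysed acylation of both secondary hydroxyls, with warming to drive the hindered axial 6β-hydroxyl to completion.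

Step 14
Reactants: 22 silyl-protected diacetate
Product: 23 6β,7α-diacetoxylabda-8,13E-dien-15-ol (target)
Conditions: HF·pyridine, pyridine, THF, 0 °C → rt
Reagents that add atoms: none
Why: Buffered fluoride cleavage of the TBDPS ether (desilylation) should leave both acetates and the allylic systems intact.

Compound list
1 | 2,6-dimethyl-1,4-benzoquinone | CC1=CC(=O)C=C(C)C1=O | starting material
2 | 4-methylpenta-1,3-diene | CC(C)=CC=C | starting material
3 | (4aR,8aS)-2,5,5,8a-tetramethyl-4a,5,8,8a-tetrahydronaphthalene-1,4-dione (cis adduct) | O=C1C=C(C)C(=O)[C@@]2(C)CC=CC(C)(C)[C@@H]12 | intermediate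
4 | (8aS)-2,5,5,8a-tetramethyl-4-(triethylsilyloxy)-8,8a-dihydronaphthalen-1(5H)-one | CC[Si](CC)(CC)OC1=C2C(C)(C)C=CC[C@]2(C)C(=O)C(C)=C1 | intermediate
5 | (8aS)-2,5,5,8a-tetramethyl-4-(triethylsilyloxy)-6,7,8,8a-tetrahydronaphthalen-1(5H)-one | CC[Si](CC)(CC)OC1=C2C(C)(C)CCC[C@]2(C)C(=O)C(C)=C1 | intermediate
6 | but-3-yn-1-ol | C#CCCO | starting material
7 | (but-3-yn-1-yloxy)(tert-butyl)dimethylsilane | C#CCCO[Si](C)(C)C(C)(C)C | intermediate
8 | (E)-[4-(tert-butyldimethylsilyloxy)-2-methylbut-1-enyl]dimethylalane | C[Al](C)/C=C(\C)CCO[Si](C)(C)C(C)(C)C | intermediate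
9 | lithium butyl[(E)-4-(tert-butyldimethylsilyloxy)-2-methylbut-1-enyl]dimethylalanate | [Li+].CCCC[Al-](C)(C)/C=C(\C)CCO[Si](C)(C)C(C)(C)C | intermediate
10 | (E)-5-(tert-butyldimethylsilyloxy)-3-methylpent-2-en-1-ol | OC/C=C(\C)CCO[Si](C)(C)C(C)(C)C | intermediate
11 | (E)-5-(tert-butyldimethylsilyloxy)-1-(tert-butyldiphenylsilyloxy)-3-methylpent-2-ene | CC(C)(C)[Si](C)(C)OCC/C(C)=C/CO[Si](c1ccccc1)(c1ccccc1)C(C)(C)C | intermediate
12 | (E)-5-(tert-butyldiphenylsilyloxy)-3-methylpent-3-en-1-ol | OCC/C(C)=C/CO[Si](c1ccccc1)(c1ccccc1)C(C)(C)C | intermediate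
13 | (E)-tert-butyl[(5-iodo-3-methylpent-2-en-1-yl)oxy]diphenylsilane | ICC/C(C)=C/CO[Si](c1ccccc1)(c1ccccc1)C(C)(C)C | intermediate
14 | (E)-5-(tert-butyldiphenylsilyloxy)-3-methylpent-3-enyllithium | [Li]CC/C(C)=C/CO[Si](c1ccccc1)(c1ccccc1)C(C)(C)C | intermediate
15 | dichloro[(E)-5-(tert-butyldiphenylsilyloxy)-3-methylpent-3-enyl]cerium | Cl[Ce](Cl)CC/C(C)=C/CO[Si](c1ccccc1)(c1ccccc1)C(C)(C)C | intermediate
16 | 9β-hydroxy-6-(triethylsilyloxy)-15-(tert-butyldiphenylsilyloxy)labda-5,7,13E-triene | CC[Si](CC)(CC)OC1=C2C(C)(C)CCC[C@]2(C)[C@](O)(CC/C(C)=C/CO[Si](c3ccccc3)(c3ccccc3)C(C)(C)C)C(C)=C1 | intermediate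
17 | 9β-hydroxy-15-(tert-butyldiphenylsilyloxy)labda-7,13E-dien-6-one (5α-H) | O=C1C=C(C)[C@@](O)(CC/C(C)=C/CO[Si](c3ccccc3)(c3ccccc3)C(C)(C)C)[C@@]2(C)CCCC(C)(C)[C@H]12 | intermediate
18 | 15-(tert-butyldiphenylsilyloxy)labda-8,13E-dien-6-one | O=C1CC(C)=C(CC/C(C)=C/CO[Si](c3ccccc3)(c3ccccc3)C(C)(C)C)[C@@]2(C)CCCC(C)(C)[C@H]12 | intermediate
19 | potassium 15-(tert-butyldiphenylsilyloxy)labda-6,8,13E-trien-6-olate | [K+].[O-]C1=CC(C)=C(CC/C(C)=C/CO[Si](c3ccccc3)(c3ccccc3)C(C)(C)C)[C@@]2(C)CCCC(C)(C)[C@H]12 | intermediate
20 | 7α-hydroxy-15-(tert-butyldiphenylsilyloxy)labda-8,13E-dien-6-one | O=C1[C@@H](O)C(C)=C(CC/C(C)=C/CO[Si](c3ccccc3)(c3ccccc3)C(C)(C)C)[C@@]2(C)CCCC(C)(C)[C@H]12 | intermediate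
21 | 15-(tert-butyldiphenylsilyloxy)labda-8,13E-diene-6β,7α-diol | O[C@@H]1[C@@H](O)C(C)=C(CC/C(C)=C/CO[Si](c3ccccc3)(c3ccccc3)C(C)(C)C)[C@@]2(C)CCCC(C)(C)[C@H]12 | intermediate
22 | 6β,7α-diacetoxy-15-(tert-butyldiphenylsilyloxy)labda-8,13E-diene | CC(=O)O[C@@H]1[C@@H](OC(C)=O)C(C)=C(CC/C(C)=C/CO[Si](c3ccccc3)(c3ccccc3)C(C)(C)C)[C@@]2(C)CCCC(C)(C)[C@H]12 | intermediate
23 | 6β,7α-diacetoxylabda-8,13E-dien-15-ol | CC(=O)O[C@@H]1[C@@H](OC(C)=O)C(C)=C(CC/C(C)=C/CO)[C@@]2(C)CCCC(C)(C)[C@H]12 | target

Total step count: 14.
Longest linear sequence: 11 steps (6 → 23; steps 4–8, then 9–14). The ring-system branch is 9 steps (1 → 23; steps 1–3, then 9–14).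

Steps most likely to fail

1. Step 1. The cis methyl of the diene disfavours the s-cis conformer and the diene is acid-sensitive. The cycloaddition may therefore be slow, the diene may oligomerise under the strongly acidic catalyst, or enantiofacial control may be insufficient. Fallback (resolution in place of asymmetric catalysis): from 1 and 2, an uncatalysed cycloaddition under high pressure, or one promoted by BF3·OEt2 at low temperature, gives the racemic cis adduct F1. An oxazaborolidine-catalysed borane reduction (Me-CBS, BH3·SMe2, substoichiometric hydride) is then run as a kinetic resolution past half conversion, the catalyst antipode being chosen so that the unwanted enantiomer is reduced at C6 to the antipodal C6 carbinol F2. F2 is removed by chromatography, and the unreacted enone is compound 3, where the route is rejoined.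

2. Step 11. Oxygen transfer to the dienolate may lack facial control, or the labile α-ketol may epimerise at C7 on work-up, so that the 7β-carbinol is obtained. Fallback (C7 configuration by SN2 inversion in place of facial selectivity): setting out from 18, the 7β-hydroxy ketone F3 delivered by the hydroxylation is inverted with PPh3/DIAD/AcOH (Mitsunobu reaction) to the 7α-acetoxy ketone F4. Reduction with NaBH4/CeCl3 from the α face gives the 6β-hydroxy 7α-acetate F5, and acetylation under the conditions of step 13 rejoins the route at 22.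

3. Step 10. The tertiary hydroxyl may not be expelled, leading to plain conjugate reduction or recovered 17, or the β,γ-enone may drift into conjugation in warm acetic acid. Fallback (cross-coupling in place of carbonyl addition and reductive cleavage, bypassing steps 9 and 10): setting out from 5, conjugate hydride addition at C7 (L-Selectride, THF, −78 °C) and trapping of the C9 enolate with Comins' reagent gives the C8=C9 enol triflate F6. Negishi coupling (Pd(dppf)Cl2, THF) with the alkylzinc iodide F7, made from 13 with Zn/LiCl, forms the C9–C11 bond and gives the coupled triethylsilyl enol ether F8. K2CO3/MeOH at 0 °C cleaves the enol ether with α-face protonation at C5, and the route is rejoined at 18.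

Further compounds
F1 | step 1 | racemic cis adduct (3 together with its antipode) | O=C1C=C(C)C(=O)[C@@]2(C)CC=CC(C)(C)[C@@H]12.O=C1C=C(C)C(=O)[C@]2(C)CC=CC(C)(C)[C@H]12
F2 | step 1 | antipodal C6 carbinol (6-hydroxy-7-en-9-one of ent-3) | O[C@@H]1C=C(C)C(=O)[C@]2(C)CC=CC(C)(C)[C@H]12
F3 | step 11 | 7β-hydroxy-15-(tert-butyldiphenylsilyloxy)labda-8,13E-dien-6-one | O=C1[C@H](O)C(C)=C(CC/C(C)=C/CO[Si](c3ccccc3)(c3ccccc3)C(C)(C)C)[C@@]2(C)CCCC(C)(C)[C@H]12
F4 | step 11 | 7α-acetoxy-15-(tert-butyldiphenylsilyloxy)labda-8,13E-dien-6-one | O=C1[C@@H](OC(C)=O)C(C)=C(CC/C(C)=C/CO[Si](c3ccccc3)(c3ccccc3)C(C)(C)C)[C@@]2(C)CCCC(C)(C)[C@H]12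
F5 | step 11 | 7α-acetoxy-15-(tert-butyldiphenylsilyloxy)labda-8,13E-dien-6β-ol | O[C@@H]1[C@@H](OC(C)=O)C(C)=C(CC/C(C)=C/CO[Si](c3ccccc3)(c3ccccc3)C(C)(C)C)[C@@]2(C)CCCC(C)(C)[C@H]12
F6 | step 10 | C8=C9 enol triflate of the C5=C6 triethylsilyl enol ether (from 5) | CC[Si](CC)(CC)OC1=C2C(C)(C)CCC[C@]2(C)C(OS(=O)(=O)C(F)(F)F)=C(C)C1
F7 | step 10 | (E)-5-(tert-butyldiphenylsilyloxy)-3-methylpent-3-enylzinc iodide | I[Zn]CC/C(C)=C/CO[Si](c1ccccc1)(c1ccccc1)C(C)(C)C
F8 | step 10 | 6-(triethylsilyloxy)-15-(tert-butyldiphenylsilyloxy)labda-5,8,13E-triene | CC[Si](CC)(CC)OC1=C2C(C)(C)CCC[C@]2(C)C(CC/C(C)=C/CO[Si](c3ccccc3)(c3ccccc3)C(C)(C)C)=C(C)C1
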